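**Retrosynthetic overview**
The route rests on the lone benzene ring. Its carbons read C1–CO2H, C2–OH, C3–H, C4–OH, C5–CH3, C6–(13-methyltetradecyl), with oxygen on every second carbon, as in a 6-methyl-3,5,7-trioxo acid folded so that C2 meets C7.
Last cut: the acid and the C2 phenol come from hydrolysis of a 2,2-dimethyl-1,3-benzodioxin-4-one.
Key cut: the arene C1–C6 bond is opened (retro-dehydration, retro-aldol) to an acyclic 6-(3-methyl-2,4-dioxoalkyl)-1,3-dioxin-4-one, in which the heterocycle holds C1, C2 and the carboxyl.
Chain cuts: arene C5–C6 (dianion Claisen with a fatty acyl imidazolide), arene C3–C4 (dioxinone dienolate plus propanoyl chloride), and the tail (isobutyl Grignard plus 12-bromododecanoic acid under copper catalysis).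
Ring order: the dioxinone ring is bought, the benzene ring is the only ring built (step 5), and the dioxinone ring is opened last (step 6).
Key step: step 5

Remark: the side chain is read as twelve CH2 groups ending in CH(CH3)2 (13-methyltetradecyl). The target has no stereocentre, so every sp3 centre that appears on the way is carried as a mixture.

Step 1
Reactants: 1 12-bromododecanoic acid; 2 isobutylmagnesium bromide
Product: 4 14-methylpentadecanoic acid, via bromomagnesium 12-bromododecanoate 3 (not isolated)
Conditions: 2 (3 equiv, Et2O solution) added slowly to 1, Li2CuCl4 (5 mol %), THF, −20 °C to rt; then 1 M HCl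
Reagents that add atoms: none
Why: Copper-catalysed Grignard alkyl–alkyl cross-coupling of the Kochi type, in which the first equivalent of 2 only converts the acid into the unreactive carboxylate 3 and the organocopper species formed from Li2CuCl4 and further 2 displaces the unhindered primary bromide faster than a Grignard reagent adds to a magnesium carboxylate at this temperature.

Step 2
Reactants: 4 14-methylpentadecanoic acid
Product: 6 14-methylpentadecanoyl imidazolide, via acyl imidazole-1-carboxylate 5 (not isolated)
Conditions: CDI (1.1 equiv), CH2Cl2, rt until gas evolution stops; quick cold-water wash, Na2SO4, concentrate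
Reagents that add atoms: 1,1'-carbonyldiimidazole (CDI), O=C(n1ccnc1)n1ccnc1
Why: Carboxyl activation with carbonyldiimidazole, in which the acid adds to the reagent to give mixed anhydride 5, imidazole attacks its fatty acyl carbon with loss of CO2, and the water wash removes free imidazole, whose N–H would otherwise protonate the dianion used in step 4.

Step 3
Reactants: 7 2,2,6-trimethyl-4H-1,3-dioxin-4-one; 8 propanoyl chloride
Product: 10 2,2-dimethyl-6-(2-oxobutyl)-4H-1,3-dioxin-4-one, via lithium dienolate 9 (not isolated)
Conditions: 7 (2 equiv), LiN(SiMe3)2 (2 equiv), THF, −78 °C; then 8 (1 equiv), −78 °C; 1 M HCl quench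
Reagents that add atoms: none
Why: Vinylogous (γ-selective) C-acylation of a dienolate, in which LiN(SiMe3)2 deprotonates the C6 methyl group of 7 to the cross-conjugated dienolate 9, acid chlorides acylate this dienolate at its exocyclic terminal carbon, and the second equivalent of 9 neutralises the more acidic product so that it is not acylated twice.

Step 4
Reactants: 10 2,2-dimethyl-6-(2-oxobutyl)-4H-1,3-dioxin-4-one; 6 14-methylpentadecanoyl imidazolide
Product: 12 2,2-dimethyl-6-(3,17-dimethyl-2,4-dioxooctadecyl)-4H-1,3-dioxin-4-one, via dilithium dianion 11 (not isolated)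
Conditions: 10 (2 equiv), LiN(iPr)2 (4.1 equiv), THF, −78 to −40 °C; then 6 (1 equiv) in THF, −78 to −30 °C; cold 1 M HCl to pH 3; crude material carried forward without chromatography
Reagents that add atoms: none
Why: Dianion Claisen condensation, in which the second deprotonation of 10 occurs at the CH2 of the ethyl ketone, this last-formed and most basic carbon of 11 attacks the acyl imidazolide at low temperature, the spare equivalent of 11 takes up the acidic C3' proton of the product, and the new C3' centre is racemic and enolisable, which does not matter because it ends as an sp2 ring carbon.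

Step 5
Reactants: 12 2,2-dimethyl-6-(3,17-dimethyl-2,4-dioxooctadecyl)-4H-1,3-dioxin-4-one
Product: 15 7-hydroxy-2,2,6-trimethyl-5-(13-methyltetradecyl)-4H-1,3-benzodioxin-4-one, via cyclic aldol adduct 13 (not isolated), via cyclohexadienone tautomer 14 (not isolated)
Conditions: Et3N (5 equiv), CH2Cl2, 0 °C to rt, overnight; then vigorous stirring with 1 M aq HCl, rt
Reagents that add atoms: none
Why: Triethylamine reversibly removes a proton from the C1' methylene of 12 (flanked by dioxinone C6 and the C2' ketone); the delocalised anion is nucleophilic at the dioxinone α-carbon C5, which adds to the chain-bearing C4' ketone carbon to give 13 and so forms the C1–C6 bond of the future arene. Loss of water across C4a–C5 of 13 (E1cB) gives dienone 14, and enolisation of its C7 ketone delivers the phenol, so aromatisation pulls the reversible aldol forward and the acid wash dehydrates any 13 that remains. The closest known reaction type is the base-mediated cycloaromatisation of 6-(2,4-dioxoalkyl)-1,3-dioxin-4-ones to isopropylidene-protected resorcylates, the laboratory counterpart of polyketide aldol folding. Only one ring is made, the carbocycle, and it closes in a 6-(enolexo)-exo-trig aldol mode. The sp3 centres of 13 and 14 arise without control and all become sp2 ring carbons, so no stereocentre has to be set. The step needs C–C closure at C5 rather than attack of a diketone enol oxygen on C6 (O-cyclisation) or Claisen or lactone closure at the carboxyl carbon: the acetonide ties up the carboxyl and holds it away from the chain, which shuts the last two paths, the C3' methyl group lowers the enol content of the 1,3-diketone so that C4' stays electrophilic, and a weak amine base avoids retro-Claisen cleavage.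

Step 6
Reactants: 15 7-hydroxy-2,2,6-trimethyl-5-(13-methyltetradecyl)-4H-1,3-benzodioxin-4-one
Product: 17 2,4-dihydroxy-5-methyl-6-(13-methyltetradecyl)benzoic acid (target), via dipotassium resorcylate salt 16 (not isolated)
Conditions: 5 M aq KOH (10 equiv), DMSO, 60 °C, argon; cool to 0 °C, 1 M HCl to pH 3, immediate extraction into Et2O, concentrate below 30 °C
Reagents that add atoms: potassium hydroxide (its oxygen ends in the carboxyl group), [K+].[OH-]
Why: Saponification of an acylal-type aryl lactone, in which hydroxide adds to the C4 carbonyl, the opened hemiketal aryl ether collapses with loss of acetone to free the C2 phenol, and the acid is kept as the base-stable salt 16 until a short, cold acidification that leaves little time for ipso-protonation and loss of CO2.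

**Compound list**
1 | 12-bromododecanoic acid | OC(=O)CCCCCCCCCCCBr | starting material
2 | isobutylmagnesium bromide | CC(C)C[Mg]Br | starting material
3 | bromomagnesium 12-bromododecanoate | BrCCCCCCCCCCCC(=O)O[Mg]Br | intermediate
4 | 14-methylpentadecanoic acid | CC(C)CCCCCCCCCCCCC(=O)O | intermediate
5 | 14-methylpentadecanoyl 1H-imidazole-1-carboxylate (mixed anhydride) | CC(C)CCCCCCCCCCCCC(=O)OC(=O)n1ccnc1 | intermediate
6 | 14-methylpentadecanoyl imidazolide, 1-(1H-imidazol-1-yl)-14-methylpentadecan-1-one | CC(C)CCCCCCCCCCCCC(=O)n1ccnc1 | intermediate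
7 | 2,2,6-trimethyl-4H-1,3-dioxin-4-one | CC1=CC(=O)OC(C)(C)O1 | starting material
8 | propanoyl chloride | CCC(Cl)=O | starting material
9 | lithium 2,2-dimethyl-6-methylidene-6H-1,3-dioxin-4-olate (dienolate of 7) | C=C1C=C(O[Li])OC(C)(C)O1 | intermediate
10 | 2,2-dimethyl-6-(2-oxobutyl)-4H-1,3-dioxin-4-one | CCC(=O)CC1=CC(=O)OC(C)(C)O1 | intermediate
11 | dilithium dianion of 10, drawn as the bis-enolate deprotonated at C1' and C3' (alkene geometry undefined) | CC=C(O[Li])C=C1C=C(O[Li])OC(C)(C)O1 | intermediate
12 | 2,2-dimethyl-6-(3,17-dimethyl-2,4-dioxooctadecyl)-4H-1,3-dioxin-4-one (racemic at C3', keto–enol mixture) | CC(C)CCCCCCCCCCCCC(=O)C(C)C(=O)CC1=CC(=O)OC(C)(C)O1 | intermediate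
13 | 5-hydroxy-2,2,6-trimethyl-5-(13-methyltetradecyl)-5,6-dihydro-4aH-1,3-benzodioxine-4,7-dione (diastereomer mixture) | CC(C)CCCCCCCCCCCCC1(O)C(C)C(=O)C=C2OC(C)(C)OC(=O)C12 | intermediate
14 | 2,2,6-trimethyl-5-(13-methyltetradecyl)-4H-1,3-benzodioxine-4,7(6H)-dione (racemic) | CC(C)CCCCCCCCCCCCC1=C2C(=O)OC(C)(C)OC2=CC(=O)C1C | intermediate
15 | 7-hydroxy-2,2,6-trimethyl-5-(13-methyltetradecyl)-4H-1,3-benzodioxin-4-one | CC(C)CCCCCCCCCCCCc1c(C)c(O)cc2OC(C)(C)OC(=O)c12 | intermediate
16 | dipotassium 2-hydroxy-5-methyl-6-(13-methyltetradecyl)-4-oxidobenzoate | [K+].[K+].CC(C)CCCCCCCCCCCCc1c(C)c([O-])cc(O)c1C(=O)[O-] | intermediate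
17 | 2,4-dihydroxy-5-methyl-6-(13-methyltetradecyl)benzoic acid (achiral) | Cc1c(O)cc(O)c(C(=O)O)c1CCCCCCCCCCCCC(C)C | target

**Step count**
Total steps: 6 (convergent). Longest linear sequence: 5 steps (1, 2, 4, 5, 6).

**Steps most likely to fail**

**Step 4.**
- Risk: proton transfer may outrun C-acylation. The dianion can act as a base towards the enolisable imidazolide and towards the more acidic product, so conversion stalls, and acylation on oxygen or at C1' may compete.
- Fallback: this replaces acylation by aldol addition and oxidation. It sets out from 6 and 10 and comes back at 12.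
- Imidazolide 6 is reduced with i-Bu2AlH in CH2Cl2 at −78 °C to 14-methylpentadecanal F1.
- Dianion 11, made from 10 as in step 4, is added to this aldehyde at −78 °C. The aldehyde is a stronger electrophile, and its aldolate cannot protonate the dianion.
- This gives 6-(4-hydroxy-3,17-dimethyl-2-oxooctadecyl)-2,2-dimethyl-4H-1,3-dioxin-4-one F2 as a diastereomer mixture.
- Oxidation of the secondary alcohol with Dess–Martin periodinane in CH2Cl2 then gives 12.

**Step 5.**
- Risk: slow aldol closure onto the hindered, α-branched ketone may let O-cyclisation or retro-Claisen chain cleavage compete.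
- Fallback: this changes the aldol donor. It sets out from 12 and comes back at 17, which also bypasses step 6.
- Heating 12 in toluene at about 110 °C with benzyl alcohol expels acetone by a retro-hetero-Diels–Alder reaction and gives the acylketene 6,20-dimethylhenicos-1-ene-1,3,5,7-tetrone F3.
- The alcohol traps this ketene as benzyl 6,20-dimethyl-3,5,7-trioxohenicosanoate F4.
- The C2 methylene of this ester is a true β-keto ester carbon and a better aldol donor than dioxinone C5. Cs2CO3 in THF followed by HCl should therefore close and aromatise it to benzyl 2,4-dihydroxy-5-methyl-6-(13-methyltetradecyl)benzoate F5.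
- Hydrogenolysis (H2, Pd/C, EtOAc, rt) releases 17 under neutral conditions.

**Step 6.**
- Risk: hydroxide attack at a carbonyl flanked by two ortho substituents and deactivated by the para phenoxide may be sluggish and demand heat. Loss of CO2 through ipso-protonation of the electron-rich ring may then occur in hot base or on acidification.
- Fallback: this caps the C7 oxygen first. It sets out from 15 and comes back at 17.
- O-Benzylation (benzyl bromide, K2CO3, DMF, rt) gives 7-(benzyloxy)-2,2,6-trimethyl-5-(13-methyltetradecyl)-4H-1,3-benzodioxin-4-one F6, which can no longer form the deactivating phenoxide.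
- Aqueous KOH in DMSO at lower temperature, followed by cold acidification, should give the less decarboxylation-prone 4-(benzyloxy)-2-hydroxy-5-methyl-6-(13-methyltetradecyl)benzoic acid F7.
- Hydrogenolysis (H2, Pd/C, EtOAc, rt) uncovers the C4 phenol and gives 17 without further acid or base.

**Further compounds**
F1 | step 4 | 14-methylpentadecanal | CC(C)CCCCCCCCCCCCC=O
F2 | step 4 | 6-(4-hydroxy-3,17-dimethyl-2-oxooctadecyl)-2,2-dimethyl-4H-1,3-dioxin-4-one (diastereomer mixture) | CC(C)CCCCCCCCCCCCC(O)C(C)C(=O)CC1=CC(=O)OC(C)(C)O1
F3 | step 5 | 6,20-dimethylhenicos-1-ene-1,3,5,7-tetrone (acylketene) | CC(C)CCCCCCCCCCCCC(=O)C(C)C(=O)CC(=O)C=C=O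
F4 | step 5 | benzyl 6,20-dimethyl-3,5,7-trioxohenicosanoate | CC(C)CCCCCCCCCCCCC(=O)C(C)C(=O)CC(=O)CC(=O)OCc1ccccc1
F5 | step 5 | benzyl 2,4-dihydroxy-5-methyl-6-(13-methyltetradecyl)benzoate | CC(C)CCCCCCCCCCCCc1c(C)c(O)cc(O)c1C(=O)OCc1ccccc1
F6 | step 6 | 7-(benzyloxy)-2,2,6-trimethyl-5-(13-methyltetradecyl)-4H-1,3-benzodioxin-4-one | CC(C)CCCCCCCCCCCCc1c(C)c(OCc3ccccc3)cc2OC(C)(C)OC(=O)c12
F7 | step 6 | 4-(benzyloxy)-2-hydroxy-5-methyl-6-(13-methyltetradecyl)benzoic acid | CC(C)CCCCCCCCCCCCc1c(C)c(OCc2ccccc2)cc(O)c1C(=O)O
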